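**Plan**
1. Retrosynthesis: Wittig cuts at C11'=C12' and C11=C12 give the ε‑C15 aldehyde 13, the C10 trienedial 20 and the acetylenic C15 phosphonium salt 19. Salt 19 is cut at C6–C7 (Sonogashira coupling of the enol triflate of (4R,6R)‑actinol with enynol 1).
2. In 13 the 7'E double bond is traced to a 7',8'‑triple bond and the ε‑ring (C1'–C6') is contracted by excising C4'. Its C3'(OH)–C4'H=C5'(CH3) triad, with unsubstituted C4' between the carbinol carbon and the methyl‑bearing carbon, is what a one‑carbon ring expansion of a 2‑methylcyclopentanone enol ether delivers. C6', γ to oxygen in the six‑membered ring and next to the gem‑dimethyl carbon C1', is the β‑carbon of 2,4,4‑trimethylcyclopent‑2‑enone 3.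
3. Forward: conjugate alkynylation of 3 with enyne 2 (enolate trapped as silyl enol ether) → cyclopropanation → oxidative expansion of the five‑ to the six‑membered enone → 1,2‑reduction → trans‑semireduction of the alkyne → oxidation to 13. Separately 14 → 19, extension with 20 to the C25 aldehyde and its phosphonium salt; final Wittig with 13, then desilylation.
4. Stereochemistry: C6' from the catalyst‑controlled conjugate addition; C3' from substrate‑controlled hydride delivery (OH trans to the C6' chain); C3 from (4R,6R)‑actinol. 9E and 9'E come from enynol 1, 7'E from trans‑hydrosilylation/protodesilylation, 11E and 11'E from Wittig olefination followed by thermal Z→E equilibration.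

Key step: step 4

Remark: compounds 1, 3, 14 and 20 are taken as purchasable; carotenoid numbering (primed = ε half) is used for atoms, and the CIP letter at the carbon that becomes C6' changes along the route only because substituent priorities change (the spatial arrangement stays the same).

**Route**

Step 1
Reactants: 1 (E)-3-methylpent-2-en-4-yn-1-ol
Product: 2 tert-butyldimethyl{[(2E)-3-methylpent-2-en-4-yn-1-yl]oxy}silane
Conditions: TBSCl, imidazole, DMF, 0 °C→rt
Reagents that add atoms: tert-butyldimethylsilyl chloride CC(C)(C)[Si](C)(C)Cl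
Why: Standard silylation of a primary allylic alcohol masks the hydroxyl for the organoaluminium chemistry of step 2; no stereocentre is involved.

Step 2
Reactants: 2 tert-butyldimethyl{[(2E)-3-methylpent-2-en-4-yn-1-yl]oxy}silane; 3 2,4,4-trimethylcyclopent-2-en-1-one
Product: 6 tert-butyldimethyl{[(2E)-3-methyl-5-[(1S)-2,5,5-trimethyl-3-(trimethylsilyloxy)cyclopent-2-en-1-yl]pent-2-en-4-yn-1-yl]oxy}silane, via alkynyl(diisobutyl)alane 4 (not isolated), via aluminium enolate 5 (not isolated)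
Conditions: DIBAL-H (1 equiv), Et3N (5 mol %), hexanes, rt→50 °C; then 3, Cu(OTf)2 (5 mol %), chiral sulfonate-bearing NHC–Ag complex (2.5 mol %, antipode that gives 1S), THF, −30→4 °C; then TMSOTf, −78→0 °C
Reagents that add atoms: trimethylsilyl trifluoromethanesulfonate C[Si](C)(C)OS(=O)(=O)C(F)(F)F
Why: Cu–NHC‑catalysed enantioselective conjugate addition of an in situ alkynylaluminium reagent to a cyclic enone should place the alkynyl group on C3 of 3 (the future C6') with the catalyst choosing the enone face, and O‑silylation of the aluminium enolate fixes the tetrasubstituted enol ether needed in step 3.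

Step 3
Reactants: 6 tert-butyldimethyl{[(2E)-3-methyl-5-[(1S)-2,5,5-trimethyl-3-(trimethylsilyloxy)cyclopent-2-en-1-yl]pent-2-en-4-yn-1-yl]oxy}silane
Product: 7 (1S,2S,5S)-2-[(3E)-5-(tert-butyldimethylsilyloxy)-3-methylpent-3-en-1-yn-1-yl]-1,3,3-trimethyl-5-(trimethylsilyloxy)bicyclo[3.1.0]hexane
Conditions: Et2Zn (2 equiv), CH2I2 (2 equiv), toluene, 0 °C→rt; pyridine quench
Reagents that add atoms: diiodomethane ICI
Why: Furukawa–Simmons–Smith cyclopropanation should occur only at the electron‑rich silyl enol ether (the alkyne is inert and the enyne alkene is deactivated), anti to the alkynyl group; both new centres are erased in step 4, so the face of attack is immaterial.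

Step 4
Reactants: 7 (1S,2S,5S)-2-[(3E)-5-(tert-butyldimethylsilyloxy)-3-methylpent-3-en-1-yn-1-yl]-1,3,3-trimethyl-5-(trimethylsilyloxy)bicyclo[3.1.0]hexane
Product: 9 (4R)-4-[(3E)-5-(tert-butyldimethylsilyloxy)-3-methylpent-3-en-1-yn-1-yl]-3,5,5-trimethylcyclohex-2-en-1-one, via β-chloro ketone 8 (not isolated)
Conditions: FeCl3 (2.2 equiv), pyridine (1 equiv), DMF, 0 °C→rt; then NaOAc, MeOH, 40 °C
Reagents that add atoms: none
Why: FeCl3 desilylates the cyclopropanol ether and oxidises it by one electron to a cyclopropyloxy radical, whose β‑scission cuts the bond shared by the three‑ and five‑membered rings (C3'–C5'), so that the former carbenoid carbon C4' becomes a ring member and the five‑membered ring grows to the six‑membered ring C1'–C6'; chlorine transfer from a second FeCl3 gives the tertiary β‑chloro ketone 8 and acetate‑mediated E1cB loss of HCl gives enone 9. The closest known reaction type is the FeCl3‑mediated one‑carbon ring expansion of 1‑siloxybicyclo[n.1.0]alkanes to cycloalk‑2‑enones (Ito–Saegusa ring expansion). No ring is closed: the cyclopropane is opened and its CH2 is inserted between the carbonyl carbon and the α‑carbon of the cyclopentanone. No new stereocentre remains in 9 (C5' of 8 is a transient mixture that becomes sp2), and the C6' centre from step 2 is not part of the radical or the enolate and should be carried through unchanged. The step needs scission of the internal and not the external cyclopropane bonds, and elimination towards C4' and not towards C6' or the methyl group; the first is secured by the C5' methyl group (tertiary radical plus relief of bicyclic strain), the second by the acidity of the C4' hydrogens α to the carbonyl. The C6' substituent is carried as an alkyne because 3‑exo cyclisation of the C5' radical onto it is unfavourable, whereas a dienyl group would offer an allyl‑stabilised radical trap.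

Step 5
Reactants: 9 (4R)-4-[(3E)-5-(tert-butyldimethylsilyloxy)-3-methylpent-3-en-1-yn-1-yl]-3,5,5-trimethylcyclohex-2-en-1-one
Product: 10 (1R,4R)-4-[(3E)-5-(tert-butyldimethylsilyloxy)-3-methylpent-3-en-1-yn-1-yl]-3,5,5-trimethylcyclohex-2-en-1-ol
Conditions: L-Selectride (1.2 equiv), THF, −78 °C; then H2O
Reagents that add atoms: none
Why: With the C6' substituent pseudoaxial (it avoids A(1,2) strain with the C5' methyl), the C1' methyl on the opposite face is syn‑axial to the carbonyl, so the bulky hydride should do a 1,2‑reduction from the face of the alkynyl group and place the hydroxyl trans to it (3'R).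

Step 6
Reactants: 10 (1R,4R)-4-[(3E)-5-(tert-butyldimethylsilyloxy)-3-methylpent-3-en-1-yn-1-yl]-3,5,5-trimethylcyclohex-2-en-1-ol
Product: 12 (1R,4R)-4-[(1E,3E)-5-hydroxy-3-methylpenta-1,3-dien-1-yl]-3,5,5-trimethylcyclohex-2-en-1-ol, via Z-alkenylsilane 11 (not isolated)
Conditions: (EtO)3SiH (1.3 equiv), [Cp*Ru(MeCN)3]PF6 (3 mol %), CH2Cl2, 0 °C→rt; then TBAF (4 equiv), CuI (0.2 equiv), THF, rt
Reagents that add atoms: none
Why: Ru‑catalysed trans‑hydrosilylation adds H and Si anti across the alkyne, and fluoride/copper protodesilylation with retention should give the 7'E alkene (either silyl regioisomer converges), while the same fluoride removes the primary TBS ether.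

Step 7
Reactants: 12 (1R,4R)-4-[(1E,3E)-5-hydroxy-3-methylpenta-1,3-dien-1-yl]-3,5,5-trimethylcyclohex-2-en-1-ol
Product: 13 (2E,4E)-5-[(1R,4R)-4-hydroxy-2,6,6-trimethylcyclohex-2-en-1-yl]-3-methylpenta-2,4-dienal
Conditions: TEMPO (10 mol %), PhI(OAc)2 (1.1 equiv), CH2Cl2, rt
Reagents that add atoms: none
Why: Oxoammonium oxidation is selective for the primary dienylic alcohol over the secondary allylic C3' hydroxyl and should stop at the aldehyde without touching the double‑bond geometry.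

Step 8
Reactants: 14 (4R,6R)-4-hydroxy-2,2,6-trimethylcyclohexan-1-one
Product: 15 (4R,6R)-4-(tert-butyldimethylsilyloxy)-2,2,6-trimethylcyclohexan-1-one
Conditions: TBSCl, imidazole, DMF, rt
Reagents that add atoms: tert-butyldimethylsilyl chloride CC(C)(C)[Si](C)(C)Cl
Why: Standard silylation protects the secondary alcohol (future C3, configuration from the chiral pool) for enolate and phosphonium chemistry.

Step 9
Reactants: 15 (4R,6R)-4-(tert-butyldimethylsilyloxy)-2,2,6-trimethylcyclohexan-1-one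
Product: 17 (4R)-4-(tert-butyldimethylsilyloxy)-2,6,6-trimethylcyclohex-1-en-1-yl trifluoromethanesulfonate, via lithium enolate 16 (not isolated)
Conditions: LDA, THF, −78 °C; then PhNTf2, −78 °C→rt
Reagents that add atoms: N-phenylbis(trifluoromethanesulfonimide) O=S(=O)(N(c1ccccc1)S(=O)(=O)C(F)(F)F)C(F)(F)F
Why: C6 is the only enolisable position (C2 is quaternary), so the enolate and the tetrasubstituted enol triflate should form regiospecifically; the C6 centre is erased and the silyloxy centre is untouched.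

Step 10
Reactants: 17 (4R)-4-(tert-butyldimethylsilyloxy)-2,6,6-trimethylcyclohex-1-en-1-yl trifluoromethanesulfonate; 1 (E)-3-methylpent-2-en-4-yn-1-ol
Product: 18 (2E)-5-[(4R)-4-(tert-butyldimethylsilyloxy)-2,6,6-trimethylcyclohex-1-en-1-yl]-3-methylpent-2-en-4-yn-1-ol
Conditions: Pd(PPh3)4 (5 mol %), CuI (10 mol %), Et3N, DMF, rt
Reagents that add atoms: none
Why: Sonogashira coupling of a hindered cyclohexenyl triflate with a terminal enyne forms the C6–C7 bond and installs the 7,8‑triple bond with the 9E geometry of 1 retained.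

Step 11
Reactants: 18 (2E)-5-[(4R)-4-(tert-butyldimethylsilyloxy)-2,6,6-trimethylcyclohex-1-en-1-yl]-3-methylpent-2-en-4-yn-1-ol
Product: 19 [(2E)-5-[(4R)-4-(tert-butyldimethylsilyloxy)-2,6,6-trimethylcyclohex-1-en-1-yl]-3-methylpent-2-en-4-yn-1-yl]triphenylphosphonium bromide
Conditions: PPh3·HBr, CH2Cl2, 0 °C→rt
Reagents that add atoms: triphenylphosphine hydrobromide [Br-].[PH+](c1ccccc1)(c1ccccc1)c1ccccc1
Why: Acid‑assisted ionisation of the primary allylic alcohol and capture by PPh3 at the unhindered terminus is the classical C15 Wittig‑salt formation; the aprotic medium should spare the secondary silyl ether.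

Step 12
Reactants: 19 [(2E)-5-[(4R)-4-(tert-butyldimethylsilyloxy)-2,6,6-trimethylcyclohex-1-en-1-yl]-3-methylpent-2-en-4-yn-1-yl]triphenylphosphonium bromide; 20 (2E,4E,6E)-2,7-dimethylocta-2,4,6-trienedial
Product: 22 (2E,4E,6E,8E,10E)-13-[(4R)-4-(tert-butyldimethylsilyloxy)-2,6,6-trimethylcyclohex-1-en-1-yl]-2,7,11-trimethyltrideca-2,4,6,8,10-pentaen-12-ynal, via C15 ylide 21 (not isolated)
Conditions: 20 (2.5 equiv), NaOMe, CH2Cl2–MeOH, 0 °C→rt; brief reflux in EtOH; chromatography
Reagents that add atoms: none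
Why: Wittig olefination with excess dialdehyde should stop at the mono‑adduct, and the hindered 11Z fraction from the semi‑stabilised ylide equilibrates thermally to 11E.

Step 13
Reactants: 22 (2E,4E,6E,8E,10E)-13-[(4R)-4-(tert-butyldimethylsilyloxy)-2,6,6-trimethylcyclohex-1-en-1-yl]-2,7,11-trimethyltrideca-2,4,6,8,10-pentaen-12-ynal
Product: 23 (2E,4E,6E,8E,10E)-13-[(4R)-4-(tert-butyldimethylsilyloxy)-2,6,6-trimethylcyclohex-1-en-1-yl]-2,7,11-trimethyltrideca-2,4,6,8,10-pentaen-12-yn-1-ol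
Conditions: NaBH4, MeOH–THF, 0 °C
Reagents that add atoms: none
Why: Borohydride reduces the polyenal to the primary allylic alcohol by 1,2‑addition and leaves the polyene and alkyne intact.

Step 14
Reactants: 23 (2E,4E,6E,8E,10E)-13-[(4R)-4-(tert-butyldimethylsilyloxy)-2,6,6-trimethylcyclohex-1-en-1-yl]-2,7,11-trimethyltrideca-2,4,6,8,10-pentaen-12-yn-1-ol
Product: 24 [(2E,4E,6E,8E,10E)-13-[(4R)-4-(tert-butyldimethylsilyloxy)-2,6,6-trimethylcyclohex-1-en-1-yl]-2,7,11-trimethyltrideca-2,4,6,8,10-pentaen-12-yn-1-yl]triphenylphosphonium bromide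
Conditions: PPh3·HBr, CH2Cl2, 0 °C→rt
Reagents that add atoms: triphenylphosphine hydrobromide [Br-].[PH+](c1ccccc1)(c1ccccc1)c1ccccc1
Why: The polyenylic primary alcohol ionises readily and PPh3 should attack the terminal carbon, as in the formation of apo‑carotenyl Wittig salts; the acid‑sensitive ε‑ring is not yet present.

Step 15
Reactants: 24 [(2E,4E,6E,8E,10E)-13-[(4R)-4-(tert-butyldimethylsilyloxy)-2,6,6-trimethylcyclohex-1-en-1-yl]-2,7,11-trimethyltrideca-2,4,6,8,10-pentaen-12-yn-1-yl]triphenylphosphonium bromide; 13 (2E,4E)-5-[(1R,4R)-4-hydroxy-2,6,6-trimethylcyclohex-2-en-1-yl]-3-methylpenta-2,4-dienal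
Product: 26 (3R,3'R,6'R)-3-(tert-butyldimethylsilyloxy)-7,8-didehydro-β,ε-caroten-3'-ol, via C25 ylide 25 (not isolated)
Conditions: NaOMe, CH2Cl2–MeOH, 0 °C→rt; brief reflux in EtOH under N2 in the dark; crystallisation
Reagents that add atoms: none
Why: Wittig olefination joins C11' and C12'; putting the ylide on the C25 half keeps the epimerisable, doubly allylic C6'–H out of ylide chemistry, and the hindered 11'Z fraction equilibrates thermally to E.

Step 16
Reactants: 26 (3R,3'R,6'R)-3-(tert-butyldimethylsilyloxy)-7,8-didehydro-β,ε-caroten-3'-ol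
Product: 27 (3R,3'R,6'R)-7,8-didehydro-β,ε-carotene-3,3'-diol
Conditions: TBAF, THF, 0 °C→rt, dark
Reagents that add atoms: none
Why: Fluoride cleaves the secondary silyl ether under conditions that carotenoid polyenes and the allylic 3'-hydroxyl tolerate; no stereocentre is touched.

**Compound list**
1 | (E)-3-methylpent-2-en-4-yn-1-ol | C#C/C(C)=C/CO | starting material
2 | tert-butyldimethyl{[(2E)-3-methylpent-2-en-4-yn-1-yl]oxy}silane | C#C/C(C)=C/CO[Si](C)(C)C(C)(C)C | intermediate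
3 | 2,4,4-trimethylcyclopent-2-en-1-one | CC1=CC(C)(C)CC1=O | starting material
4 | diisobutyl[(3E)-5-(tert-butyldimethylsilyloxy)-3-methylpent-3-en-1-yn-1-yl]alane | CC(C)C[Al](CC(C)C)C#C/C(C)=C/CO[Si](C)(C)C(C)(C)C | intermediate
5 | diisobutylaluminium (3S)-3-[(3E)-5-(tert-butyldimethylsilyloxy)-3-methylpent-3-en-1-yn-1-yl]-2,4,4-trimethylcyclopent-1-en-1-olate | CC1=C(O[Al](CC(C)C)CC(C)C)CC(C)(C)[C@H]1C#C/C(C)=C/CO[Si](C)(C)C(C)(C)C | intermediate
6 | tert-butyldimethyl{[(2E)-3-methyl-5-[(1S)-2,5,5-trimethyl-3-(trimethylsilyloxy)cyclopent-2-en-1-yl]pent-2-en-4-yn-1-yl]oxy}silane | CC1=C(O[Si](C)(C)C)CC(C)(C)[C@H]1C#C/C(C)=C/CO[Si](C)(C)C(C)(C)C | intermediate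
7 | (1S,2S,5S)-2-[(3E)-5-(tert-butyldimethylsilyloxy)-3-methylpent-3-en-1-yn-1-yl]-1,3,3-trimethyl-5-(trimethylsilyloxy)bicyclo[3.1.0]hexane (CH2 bridge anti to the enynyl group) | C[C@@]12C[C@]1(O[Si](C)(C)C)CC(C)(C)[C@H]2C#C/C(C)=C/CO[Si](C)(C)C(C)(C)C | intermediate
8 | (4S)-4-[(3E)-5-(tert-butyldimethylsilyloxy)-3-methylpent-3-en-1-yn-1-yl]-3-chloro-3,5,5-trimethylcyclohexan-1-one (C3 epimers) | CC1(Cl)CC(=O)CC(C)(C)[C@H]1C#C/C(C)=C/CO[Si](C)(C)C(C)(C)C | intermediate
9 | (4R)-4-[(3E)-5-(tert-butyldimethylsilyloxy)-3-methylpent-3-en-1-yn-1-yl]-3,5,5-trimethylcyclohex-2-en-1-one | CC1=CC(=O)CC(C)(C)[C@H]1C#C/C(C)=C/CO[Si](C)(C)C(C)(C)C | intermediate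
10 | (1R,4R)-4-[(3E)-5-(tert-butyldimethylsilyloxy)-3-methylpent-3-en-1-yn-1-yl]-3,5,5-trimethylcyclohex-2-en-1-ol | CC1=C[C@H](O)CC(C)(C)[C@H]1C#C/C(C)=C/CO[Si](C)(C)C(C)(C)C | intermediate
11 | (1R,4R)-4-[(1Z,3E)-5-(tert-butyldimethylsilyloxy)-3-methyl-2-(triethoxysilyl)penta-1,3-dien-1-yl]-3,5,5-trimethylcyclohex-2-en-1-ol (expected major regioisomer) | CC1=C[C@H](O)CC(C)(C)[C@H]1/C=C(\[Si](OCC)(OCC)OCC)/C(C)=C/CO[Si](C)(C)C(C)(C)C | intermediate
12 | (1R,4R)-4-[(1E,3E)-5-hydroxy-3-methylpenta-1,3-dien-1-yl]-3,5,5-trimethylcyclohex-2-en-1-ol | CC1=C[C@H](O)CC(C)(C)[C@H]1/C=C/C(C)=C/CO | intermediate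
13 | (2E,4E)-5-[(1R,4R)-4-hydroxy-2,6,6-trimethylcyclohex-2-en-1-yl]-3-methylpenta-2,4-dienal | CC1=C[C@H](O)CC(C)(C)[C@H]1/C=C/C(C)=C/C=O | intermediate
14 | (4R,6R)-4-hydroxy-2,2,6-trimethylcyclohexan-1-one (actinol) | O=C1[C@H](C)C[C@@H](O)CC1(C)C | starting material
15 | (4R,6R)-4-(tert-butyldimethylsilyloxy)-2,2,6-trimethylcyclohexan-1-one | O=C1[C@H](C)C[C@@H](O[Si](C)(C)C(C)(C)C)CC1(C)C | intermediate
16 | lithium (4R)-4-(tert-butyldimethylsilyloxy)-2,6,6-trimethylcyclohex-1-en-1-olate | [Li]OC1=C(C)C[C@@H](O[Si](C)(C)C(C)(C)C)CC1(C)C | intermediate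
17 | (4R)-4-(tert-butyldimethylsilyloxy)-2,6,6-trimethylcyclohex-1-en-1-yl trifluoromethanesulfonate | FC(F)(F)S(=O)(=O)OC1=C(C)C[C@@H](O[Si](C)(C)C(C)(C)C)CC1(C)C | intermediate
18 | (2E)-5-[(4R)-4-(tert-butyldimethylsilyloxy)-2,6,6-trimethylcyclohex-1-en-1-yl]-3-methylpent-2-en-4-yn-1-ol | OC/C=C(\C)C#CC1=C(C)C[C@@H](O[Si](C)(C)C(C)(C)C)CC1(C)C | intermediate
19 | [(2E)-5-[(4R)-4-(tert-butyldimethylsilyloxy)-2,6,6-trimethylcyclohex-1-en-1-yl]-3-methylpent-2-en-4-yn-1-yl]triphenylphosphonium bromide | [Br-].c1ccccc1[P+](c1ccccc1)(c1ccccc1)C/C=C(\C)C#CC1=C(C)C[C@@H](O[Si](C)(C)C(C)(C)C)CC1(C)C | intermediate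
20 | (2E,4E,6E)-2,7-dimethylocta-2,4,6-trienedial | O=C/C(C)=C/C=C/C=C(\C)C=O | starting material
21 | ylide of 19: [(2E)-5-[(4R)-4-(tert-butyldimethylsilyloxy)-2,6,6-trimethylcyclohex-1-en-1-yl]-3-methylpent-2-en-4-yn-1-ylidene]triphenylphosphorane | c1ccccc1P(c1ccccc1)(c1ccccc1)=C/C=C(\C)C#CC1=C(C)C[C@@H](O[Si](C)(C)C(C)(C)C)CC1(C)C | intermediate
22 | (2E,4E,6E,8E,10E)-13-[(4R)-4-(tert-butyldimethylsilyloxy)-2,6,6-trimethylcyclohex-1-en-1-yl]-2,7,11-trimethyltrideca-2,4,6,8,10-pentaen-12-ynal | O=C/C(C)=C/C=C/C=C(C)/C=C/C=C(\C)C#CC1=C(C)C[C@@H](O[Si](C)(C)C(C)(C)C)CC1(C)C | intermediate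
23 | (2E,4E,6E,8E,10E)-13-[(4R)-4-(tert-butyldimethylsilyloxy)-2,6,6-trimethylcyclohex-1-en-1-yl]-2,7,11-trimethyltrideca-2,4,6,8,10-pentaen-12-yn-1-ol | OC/C(C)=C/C=C/C=C(C)/C=C/C=C(\C)C#CC1=C(C)C[C@@H](O[Si](C)(C)C(C)(C)C)CC1(C)C | intermediate
24 | [(2E,4E,6E,8E,10E)-13-[(4R)-4-(tert-butyldimethylsilyloxy)-2,6,6-trimethylcyclohex-1-en-1-yl]-2,7,11-trimethyltrideca-2,4,6,8,10-pentaen-12-yn-1-yl]triphenylphosphonium bromide | [Br-].c1ccccc1[P+](c1ccccc1)(c1ccccc1)C/C(C)=C/C=C/C=C(C)/C=C/C=C(\C)C#CC1=C(C)C[C@@H](O[Si](C)(C)C(C)(C)C)CC1(C)C | intermediate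
25 | ylide of 24: the corresponding trideca-2,4,6,8,10-pentaen-12-yn-1-ylidene(triphenyl)phosphorane | c1ccccc1P(c1ccccc1)(c1ccccc1)=C/C(C)=C/C=C/C=C(C)/C=C/C=C(\C)C#CC1=C(C)C[C@@H](O[Si](C)(C)C(C)(C)C)CC1(C)C | intermediate
26 | (3R,3'R,6'R)-3-(tert-butyldimethylsilyloxy)-7,8-didehydro-β,ε-caroten-3'-ol | CC1=C[C@H](O)CC(C)(C)[C@H]1/C=C/C(C)=C/C=C/C(C)=C/C=C/C=C(C)/C=C/C=C(\C)C#CC1=C(C)C[C@@H](O[Si](C)(C)C(C)(C)C)CC1(C)C | intermediate
27 | (3R,3'R,6'R)-7,8-didehydro-β,ε-carotene-3,3'-diol | CC1=C[C@H](O)CC(C)(C)[C@H]1/C=C/C(C)=C/C=C/C(C)=C/C=C/C=C(C)/C=C/C=C(\C)C#CC1=C(C)C[C@@H](O)CC1(C)C | target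

**Step count and risks**
Total: 16 steps. Longest linear sequence: 9 steps (steps 1–7, 15, 16 from 1; the branch from 14 through steps 8–16 is equally long).

Steps most likely to fail:

Step 2. On the α‑methylated enone with a quaternary γ‑carbon the copper‑catalysed alkynyl transfer may be slow, so that uncatalysed 1,2‑addition of the alane and poor enantiofacial discrimination compete. Fallback, setting out from 2 and 3 and returning at 10: the lithium acetylide of 2 is transmetalated to the alkynylzinc bromide and added to 3 under TMSOTf promotion (silyl‑triflate‑promoted conjugate alkynylation) to give the racemic enol ether F1. The operations of steps 3–5 then give the racemic siloxycyclopropane F2, the racemic enone F3 and the racemic trans‑alcohol F4. F4 is esterified with (S)-2-methoxy-2-phenylacetic acid (DCC, DMAP), the diastereomeric esters are separated by chromatography, and the (1R,4R)‑ester F5 is methanolysed (K2CO3, MeOH) to 10.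

Step 6. The conjugated enyne may react sluggishly or unselectively in the hydrosilylation, and the basic fluoride stage may shift the doubly allylic C6' hydrogen or leave protodesilylation incomplete. Fallback, setting out from 10 and returning at 12: Lindlar semihydrogenation (H2, Pd/CaCO3/Pb, quinoline, EtOAc) gives the (7'Z,9'E)‑dienol silyl ether F6. Its hindered 7'Z bond is equilibrated to E with catalytic iodine in daylight to give the (7'E,9'E)‑dienol silyl ether F7, and TBAF then gives 12.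

Step 5. Hydride delivery may show poor facial selectivity if the slim alkynyl group does not hold the pseudoaxial position, giving the cis‑alcohol. Fallback, setting out from 9 and returning at 10: Luche reduction (NaBH4, CeCl3, MeOH) followed by separation gives the cis‑alcohol F8. F8 is inverted under Mitsunobu conditions (4‑nitrobenzoic acid, PPh3, DIAD) to the (1R,4R)‑4‑nitrobenzoate F9, and methanolysis (K2CO3, MeOH) gives 10.

**Further compounds**
F1 | step 2 | racemic tert-butyldimethyl{[(2E)-3-methyl-5-[2,5,5-trimethyl-3-(trimethylsilyloxy)cyclopent-2-en-1-yl]pent-2-en-4-yn-1-yl]oxy}silane | CC1=C(O[Si](C)(C)C)CC(C)(C)C1C#C/C(C)=C/CO[Si](C)(C)C(C)(C)C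
F2 | step 2 | racemic 2-[(3E)-5-(tert-butyldimethylsilyloxy)-3-methylpent-3-en-1-yn-1-yl]-1,3,3-trimethyl-5-(trimethylsilyloxy)bicyclo[3.1.0]hexane | CC12CC1(O[Si](C)(C)C)CC(C)(C)C2C#C/C(C)=C/CO[Si](C)(C)C(C)(C)C
F3 | step 2 | racemic 4-[(3E)-5-(tert-butyldimethylsilyloxy)-3-methylpent-3-en-1-yn-1-yl]-3,5,5-trimethylcyclohex-2-en-1-one | CC1=CC(=O)CC(C)(C)C1C#C/C(C)=C/CO[Si](C)(C)C(C)(C)C
F4 | step 2 | racemic trans-4-[(3E)-5-(tert-butyldimethylsilyloxy)-3-methylpent-3-en-1-yn-1-yl]-3,5,5-trimethylcyclohex-2-en-1-ol (both enantiomers) | CC1=C[C@H](O)CC(C)(C)[C@H]1C#C/C(C)=C/CO[Si](C)(C)C(C)(C)C.CC1=C[C@@H](O)CC(C)(C)[C@@H]1C#C/C(C)=C/CO[Si](C)(C)C(C)(C)C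
F5 | step 2 | (1R,4R)-4-[(3E)-5-(tert-butyldimethylsilyloxy)-3-methylpent-3-en-1-yn-1-yl]-3,5,5-trimethylcyclohex-2-en-1-yl (2S)-2-methoxy-2-phenylacetate | CC1=C[C@H](OC(=O)[C@@H](OC)c2ccccc2)CC(C)(C)[C@H]1C#C/C(C)=C/CO[Si](C)(C)C(C)(C)C
F6 | step 6 | (1R,4R)-4-[(1Z,3E)-5-(tert-butyldimethylsilyloxy)-3-methylpenta-1,3-dien-1-yl]-3,5,5-trimethylcyclohex-2-en-1-ol | CC1=C[C@H](O)CC(C)(C)[C@H]1/C=C\C(C)=C\CO[Si](C)(C)C(C)(C)C
F7 | step 6 | (1R,4R)-4-[(1E,3E)-5-(tert-butyldimethylsilyloxy)-3-methylpenta-1,3-dien-1-yl]-3,5,5-trimethylcyclohex-2-en-1-ol | CC1=C[C@H](O)CC(C)(C)[C@H]1/C=C/C(C)=C/CO[Si](C)(C)C(C)(C)C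
F8 | step 5 | (1S,4R)-4-[(3E)-5-(tert-butyldimethylsilyloxy)-3-methylpent-3-en-1-yn-1-yl]-3,5,5-trimethylcyclohex-2-en-1-ol | CC1=C[C@@H](O)CC(C)(C)[C@H]1C#C/C(C)=C/CO[Si](C)(C)C(C)(C)C
F9 | step 5 | (1R,4R)-4-[(3E)-5-(tert-butyldimethylsilyloxy)-3-methylpent-3-en-1-yn-1-yl]-3,5,5-trimethylcyclohex-2-en-1-yl 4-nitrobenzoate | CC1=C[C@H](OC(=O)c2ccc(cc2)[N+](=O)[O-])CC(C)(C)[C@H]1C#C/C(C)=C/CO[Si](C)(C)C(C)(C)C
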